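## Analysis of the target

The target is a monocyclic 1,2-dioxane (ring atoms O1, O2, C3, C4, C5, C6). C6 is a peroxyketal carbon carrying a methoxy group and a sixteen-carbon chain (C1'–C3' methylenes, C4'≡C5', an E-configured C6'=C7', seven methylenes, terminal C15'=C16'). C3 carries a hydrogen and a CH2CO2H arm. The two stereocentres, C3 (S) and C6 (R), are 1,4-related across the ring; in the chair the CH2CO2H arm and the chain are both equatorial and the methoxy group is axial, so the target is the anomerically stabilised ketal epimer. C6 can therefore be corrected with acid through reversible ionisation of the peroxyketal. C3 is a secondary carbon of a dialkyl peroxide, cannot be epimerised, and has to be set absolutely. The feature the route is built on is the array O2–C3(H)–CH2–CO2H: this is a β-peroxy carboxylic acid, the formal product of opening a 4-substituted oxetan-2-one at its C4 by a peroxide oxygen, while O1 sits on a carbon at ketone oxidation level that can carry a hydroperoxide. Sensitive groups are the O–O bond (reductants, phosphines, low-valent metals, base next to an enolisable carbonyl), the acid-labile peroxyketal, the free acid, and three C–C multiple bonds that exclude ozone, hydrogenation and radical conditions once the chain is complete. The difficulty is that no general catalytic asymmetric method makes a secondary C–OO bond, and the peroxide has to be introduced late under conditions the unsaturation survives.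

## Retrosynthetic reasoning

15 to 10 and 14. The C5'–C6' bond between the alkyne and the E-alkene is cut. This removes both C=C bonds from the peroxide-bearing half, so the peroxide can be made with ozone, and it is the one bond of the chain that a mild sp–sp2 coupling forms with retention of the E geometry. The forward reaction is a Sonogashira coupling that has to tolerate a dialkyl peroxide and a free acid.

10 to 8, through 9. The O2–C3 bond is cut, which opens the 1,2-dioxane. The O2–C3(H)–CH2–CO2H array is read as an opened β-lactone, so the precursor 8 is an acyclic hydroperoxy ketal tethered to a (4R)-oxetan-2-one. The forward step closes the ring at lactone C4 with inversion, sets C3 and releases the free acid in one operation, with no later oxidation-state change. The lactone ring is not in the target: it is made to store the C3 configuration and to activate C3, and it is cleaved in the key step. C6 is left to thermodynamics: the epimer mixture 9 is funnelled by acid to 10.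

8 to 7. The two C6–O bonds (to O1 and to the methoxy oxygen) are cut back to a 1,1-disubstituted alkene. Ozonolysis in an alcohol co-solvent puts the carbonyl oxide on the more substituted carbon, and the alcohol traps it as the methoxy hydroperoxide. The terminal alkyne and the lactone have to survive.

7 to 6. The lactone is cut at the C3–C4 and O1–C2 bonds of the oxetanone (target bond C3–CH2 of the acid arm), back to aldehyde 6 and a two-carbon acyl unit. A catalytic asymmetric [2+2] cyclocondensation sets the only stereocentre that needs absolute control, and the aldehyde oxygen ends up as a carboxyl oxygen of the target.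

6 to 1 and 3, through 5, 4 and 2. The aldehyde comes from ester 5, the methylidene from ketone 4, and the bond between the ketone carbon (target C6) and its α-methylene (target C5) from acylation of the zinc homoenolate 3 by acid chloride 2, which is made from acid 1. No protecting group is needed.

14 to 11, through 13 and 12. The vinyl iodide is cut at C–I back to terminal alkyne 12 (syn-hydrozirconation through 13 fixes the E geometry), and 12 is cut at its propargylic C–C bond to bromide 11 and an acetylide unit.

## Alternatives that were turned down

Alternative 1: the textbook disconnection. The O2–C3 bond is formed by a 6-exo-trig peroxy-Michael addition of the hydroperoxy ketal enoate A1, methyl (2E)-6-hydroperoxy-6-methoxyundec-2-en-10-ynoate, under amine base in a fluorinated alcohol, giving the dioxane ester A2. It was turned down for three reasons.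
- A1 is racemic and C3 arises by addition to a prochiral trigonal carbon with no controlling element, so A2 forms racemic at the one centre that cannot be corrected later.
- A chiral catalyst would have to activate a simple enoate, the weakest Michael acceptor, toward a weak nucleophile; a resolution discards half the material.
- The route ends at an ester, and its saponification exposes a β-peroxy ester to enolisation, retro-addition and Weitz–Scheffer-type epoxide formation. The step count is no lower.

Alternative 2: stereospecific displacement of a sulfonate. The O2–C3 bond is formed by a base-mediated 6-exo-tet SN2 reaction of the hydroperoxy ketal mesylate A3, methyl (3R)-6-hydroperoxy-6-methoxy-3-(methanesulfonyloxy)undec-10-ynoate, giving ester A4. It was turned down because the leaving group is β to an ester with acidic α-hydrogens. The base that forms the peroxide anion also triggers E1cB elimination to A1, which then cyclises along the racemic path of alternative 1 and erodes the enantiomeric purity. Avoiding this means carrying the acid as a protected alcohol, which adds protection, deprotection and a late oxidation, and the route still ends with an ester hydrolysis.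

Alternative 3: strain-release radical ring expansion. The cyclobutanol A5, methyl 2-[2-hydroxy-2-(pent-4-yn-1-yl)cyclobutyl]acetate, is oxidised with O2 and catalytic Co(acac)2. β-Scission of the alkoxy radical, capture of the C3 radical by O2 and closure of the peroxyl radical onto the ketone give the dioxanol A6, which is then ketalised. The step is attractive because it builds both C–O bonds and the ring from dioxygen. It was turned down because C3 passes through a planar secondary radical, so any configuration built into A5 is erased and A6 is racemic at C3. The radical chain is also exposed to the alkyne, and a stereodefined A5 is no shorter to make than lactone 7.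

Key step: step 7

Assumption: in the aluminium-catalysed cyclocondensation of step 5 the (S,S) ligand (from L-valinol) is taken to give (4S)-4-alkyloxetan-2-ones from unbranched aldehydes, so the (R,R) ligand (from D-valinol) is specified for 7; if the sense is the opposite, the other ligand antipode is used and nothing else changes.

## Route

Step 1
Reactants: 1 hex-5-ynoic acid
Product: 2 hex-5-ynoyl chloride
Conditions: (COCl)2, cat. DMF, CH2Cl2, 0 °C to rt; concentrated and used crude
Reagents that add atoms: oxalyl chloride, ClC(=O)C(=O)Cl
Why: Standard acid chloride formation through the Vilsmeier-type chloroiminium species; the terminal alkyne is inert and all by-products are volatile.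

Step 2
Reactants: 2 hex-5-ynoyl chloride; 3 (3-ethoxy-3-oxopropyl)zinc bromide (commercial solution in THF)
Product: 4 ethyl 4-oxonon-8-ynoate
Conditions: Pd(PPh3)4 (3 mol %), THF, 0 °C to rt
Reagents that add atoms: none
Why: Negishi acylation: zerovalent palladium inserts into the C–Cl bond, the zinc homoenolate transmetalates and reductive elimination gives the γ-keto ester. The alkylzinc halide is too weakly basic and nucleophilic to touch the terminal alkyne, the ester or the product ketone.

Step 3
Reactants: 4 ethyl 4-oxonon-8-ynoate
Product: 5 ethyl 4-methylidenenon-8-ynoate
Conditions: Ph3PCH3Br (1.3 equiv), KN(SiMe3)2 (1.2 equiv), THF, 0 °C; then 4, 0 °C to rt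
Reagents that add atoms: methyltriphenylphosphonium bromide, C[P+](c1ccccc1)(c1ccccc1)c1ccccc1.[Br-]
Why: Wittig methylenation of the ketone; the ester is not attacked by the non-stabilised ylide at this temperature. Keeping the base substoichiometric to the salt leaves only the ylide, which is too weak a base to deprotonate the terminal alkyne.

Step 4
Reactants: 5 ethyl 4-methylidenenon-8-ynoate
Product: 6 4-methylidenenon-8-ynal
Conditions: iBu2AlH (1.05 equiv), CH2Cl2, −78 °C; aqueous potassium sodium tartrate work-up
Reagents that add atoms: none
Why: Partial reduction of the ester: the tetrahedral aluminium hemiacetal is stable at −78 °C and collapses to the aldehyde only on work-up. The alkene and alkyne do not hydroaluminate at this temperature.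

Step 5
Reactants: 6 4-methylidenenon-8-ynal
Product: 7 (4R)-4-(3-methylideneoct-7-yn-1-yl)oxetan-2-one
Conditions: CH3COBr, iPr2NEt, MeAl[BnN(CH2CH(iPr)NTf)2] with the (R,R) ligand (10 mol %), CH2Cl2, −50 °C
Reagents that add atoms: acetyl bromide, CC(=O)Br
Why: Catalytic asymmetric acyl halide–aldehyde cyclocondensation: ketene is generated in the flask and adds to the aldehyde bound to the chiral trivalent aluminium complex in a formal [2+2] (aldol–lactonisation) reaction. The catalyst directs the two-carbon unit to the Si face of the aldehyde, which gives the (4R) lactone; unbranched aliphatic aldehydes are the standard substrates, and the alkene and alkyne are spectators.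

Step 6
Reactants: 7 (4R)-4-(3-methylideneoct-7-yn-1-yl)oxetan-2-one
Product: 8 (4R)-4-(3-hydroperoxy-3-methoxyoct-7-yn-1-yl)oxetan-2-one (both epimers at the ketal carbon)
Conditions: O3, CH2Cl2/MeOH 4:1, −78 °C, Sudan Red 7B as end-point indicator; N2 purge, concentration below rt, no reductive work-up
Reagents that add atoms: ozone, [O-][O+]=O; methanol, CO
Why: Ozonolysis of the 1,1-disubstituted alkene: the primary ozonide fragments to the ketone oxide and formaldehyde, and methanol traps the carbonyl oxide as the methoxy hydroperoxide. The electron-rich alkene reacts far faster than the terminal alkyne, and the lactone is inert to neutral methanol at −78 °C. The new ketal centre forms without control, which does not matter because step 7 equilibrates it.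

Step 7
Reactants: 8 (4R)-4-(3-hydroperoxy-3-methoxyoct-7-yn-1-yl)oxetan-2-one
Product: 10 2-[(3S,6R)-6-methoxy-6-(pent-4-yn-1-yl)-1,2-dioxan-3-yl]acetic acid, via C6-epimeric dioxane acid mixture 9 (not isolated)
Conditions: Cs2CO3 (1.2 equiv), MeCN (0.01 M), 0 °C to rt; then MsOH (2.6 equiv), MeOH (10 equiv), 3 Å molecular sieves, rt
Reagents that add atoms: none
Why: Proposed new method: Cs2CO3 deprotonates only the hydroperoxy ketal of 8, and the peroxide anion, a weakly basic α-effect nucleophile, attacks lactone C4 from the face opposite the ring oxygen in a 6-exo-tet SN2 alkyl–oxygen cleavage that forms the O2–C3 bond, closes the 1,2-dioxane and releases the carboxylate, driven by the strain of the four-membered ring. The closest known reaction types are the base-mediated intramolecular alkylation of hydroperoxy ketals by secondary sulfonates, the intramolecular opening of oxetanes by hydroperoxides with inversion, and the SN2 opening of 4-alkyl β-lactones at C4 by azide, thiolate or carboxylate; a peroxide oxygen has not been used in this last role. C3 is set by inversion, so the (4R) centre of 8 becomes (3S). C6 is not controlled in the ring closure: both ketal epimers of 8 cyclise to 9, and the acid stage then equilibrates C6 by reversible ionisation of the peroxyketal toward the chair with axial OMe (anomeric effect) and equatorial chain and CH2CO2H arm, which is 10; any remaining C6 epimer is separated and returned to the acid stage. The step needs alkylation at C4 and not acylation at C2 (acyl attack would close an eight-membered perester, C4 lies at six-ring distance, and weakly basic anions prefer C4 of β-lactones), ring closure and not oligomerisation (high dilution), and substitution and not elimination (carbonate cannot enolise the lactone, and in the planar four-membered ring the C4–O bond is orthogonal to the enolate π-system). Only a few equivalents of MeOH are present in the acid stage, so esterification of the acid should not compete, and exchange of the methoxy group with MeOH is degenerate.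

Step 8
Reactants: 11 9-bromonon-1-ene
Product: 12 undec-1-en-10-yne
Conditions: LiC≡CH·H2NCH2CH2NH2 (1.5 equiv), DMSO, 0 °C to rt
Reagents that add atoms: lithium acetylide ethylenediamine complex, [Li+].[C-]#C.NCCN
Why: SN2 alkylation of the acetylide by the unhindered primary bromide in a dipolar aprotic solvent; the remote terminal alkene is unaffected.

Step 9
Reactants: 12 undec-1-en-10-yne
Product: 14 (1E)-1-iodoundeca-1,10-diene, via alkenylzirconocene chloride 13 (not isolated)
Conditions: Cp2Zr(H)Cl (1.05 equiv), THF, rt; then I2, 0 °C
Reagents that add atoms: iodine, II; Cp2Zr(H)Cl, [H][Zr](Cl)(C1C=CC=C1)C1C=CC=C1 (its zirconocene unit stays only in intermediate 13)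
Why: Hydrozirconation–iodination: syn addition of Zr–H places zirconium on the terminal carbon, and iodinolysis with retention gives the pure E vinyl iodide. The terminal alkyne reacts faster than the terminal alkene, so one equivalent of the hydride should leave the alkene untouched.

Step 10
Reactants: 10 2-[(3S,6R)-6-methoxy-6-(pent-4-yn-1-yl)-1,2-dioxan-3-yl]acetic acid; 14 (1E)-1-iodoundeca-1,10-diene
Product: 15 2-[(3S,6R)-6-[(6E)-hexadeca-6,15-dien-4-yn-1-yl]-6-methoxy-1,2-dioxan-3-yl]acetic acid (target)
Conditions: Pd(PPh3)4 (5 mol %), CuI (10 mol %), Et3N (5 equiv), degassed THF, rt; dilute citric acid work-up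
Reagents that add atoms: none
Why: Sonogashira coupling: oxidative addition of zerovalent palladium to the vinyl iodide is fast at rt and keeps the E geometry, and the copper acetylide transmetalates under amine base, which also carries the acid as its ammonium salt. Saturated dialkyl peroxides and peroxyketals belong to the substrate classes that survive palladium-catalysed couplings at rt, and neither stereocentre is touched.

## Compound list

1 | hex-5-ynoic acid | C#CCCCC(=O)O | starting material
2 | hex-5-ynoyl chloride | C#CCCCC(=O)Cl | intermediate
3 | (3-ethoxy-3-oxopropyl)zinc bromide | CCOC(=O)CC[Zn]Br | starting material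
4 | ethyl 4-oxonon-8-ynoate | CCOC(=O)CCC(=O)CCCC#C | intermediate
5 | ethyl 4-methylidenenon-8-ynoate | CCOC(=O)CCC(=C)CCCC#C | intermediate
6 | 4-methylidenenon-8-ynal | O=CCCC(=C)CCCC#C | intermediate
7 | (4R)-4-(3-methylideneoct-7-yn-1-yl)oxetan-2-one | C#CCCCC(=C)CC[C@@H]1CC(=O)O1 | intermediate
8 | (4R)-4-(3-hydroperoxy-3-methoxyoct-7-yn-1-yl)oxetan-2-one, both epimers at the ketal carbon | C#CCCCC(OC)(OO)CC[C@@H]1CC(=O)O1 | intermediate
9 | 2-[(3S)-6-methoxy-6-(pent-4-yn-1-yl)-1,2-dioxan-3-yl]acetic acid, both epimers at C6 (caesium salt in the flask) | C#CCCCC1(OC)CC[C@@H](CC(=O)O)OO1 | intermediate (not isolated)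
10 | 2-[(3S,6R)-6-methoxy-6-(pent-4-yn-1-yl)-1,2-dioxan-3-yl]acetic acid | C#CCCC[C@]1(OC)CC[C@@H](CC(=O)O)OO1 | intermediate
11 | 9-bromonon-1-ene | C=CCCCCCCCBr | starting material
12 | undec-1-en-10-yne | C=CCCCCCCCC#C | intermediate
13 | chlorobis(cyclopentadienyl)[(1E)-undeca-1,10-dien-1-yl]zirconium | C=CCCCCCCC/C=C/[Zr](Cl)(C1C=CC=C1)C1C=CC=C1 | intermediate (not isolated)
14 | (1E)-1-iodoundeca-1,10-diene | C=CCCCCCCC/C=C/I | intermediate
15 | 2-[(3S,6R)-6-[(6E)-hexadeca-6,15-dien-4-yn-1-yl]-6-methoxy-1,2-dioxan-3-yl]acetic acid (CNP0125368.1) | C=CCCCCCCC/C=C/C#CCCC[C@]1(OC)CC[C@@H](CC(=O)O)OO1 | target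

## Step count and risk

Total: 10 steps. Longest linear sequence: 8 steps (steps 1 to 7, then step 10); steps 8 and 9 form the side branch.

Step 7 (key step, proposed new method). Most likely to go wrong: attack of the peroxide anion on a lactone carbonyl of a second molecule (acyl–oxygen cleavage and oligomerisation) instead of the intramolecular alkylation at C4, base-induced opening of the lactone by elimination, or incomplete funnelling of C6 in the acid stage. The fallback uses the known intramolecular opening of an oxetane by a hydroperoxide. It sets out from 7 and comes back at 10.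
- LiBH4 in THF should reduce the lactone of 7 to (3R)-6-methylideneundec-10-yne-1,3-diol F1, with the stereocentre untouched.
- Selective sulfonylation of the primary hydroxyl (TsCl, pyridine, −20 °C) should give (3R)-3-hydroxy-6-methylideneundec-10-yn-1-yl 4-methylbenzenesulfonate F2.
- KOtBu in THF should close (2R)-2-(3-methylideneoct-7-yn-1-yl)oxetane F3 by attack of the secondary alkoxide on the primary carbon, again without touching the stereocentre.
- Ozonolysis as in step 6 should give (2R)-2-(3-hydroperoxy-3-methoxyoct-7-yn-1-yl)oxetane F4.
- Catalytic Yb(OTf)3 or TMSOTf in CH2Cl2 should bring about the 6-exo opening of the oxetane at its substituted carbon with inversion; after the MsOH/MeOH equilibration of C6 this gives 2-[(3S,6R)-6-methoxy-6-(pent-4-yn-1-yl)-1,2-dioxan-3-yl]ethan-1-ol F5.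
- Oxidation of the primary alcohol with catalytic TEMPO and PhI(OAc)2 in MeCN/water, which dialkyl peroxides tolerate, returns the route to 10.

This costs four more steps, which is what the lactone is meant to save.

Step 5. Most likely to go wrong: insufficient facial discrimination or slow turnover with this aldehyde, with ketene self-condensation taking over. The fallback builds the same lactone from an enzymatically reduced β-keto ester. It sets out from 6 and comes back at 7.
- A Roskamp homologation (ethyl diazoacetate, catalytic SnCl2, CH2Cl2) should give ethyl 6-methylidene-3-oxoundec-10-ynoate F6.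
- A commercial ketoreductase of (R)-selectivity with NADPH recycling should reduce it to ethyl (3R)-3-hydroxy-6-methylideneundec-10-ynoate F7 without touching the alkene or alkyne.
- LiOH in THF/water should give (3R)-3-hydroxy-6-methylideneundec-10-ynoic acid F8.
- Lactonisation by carboxyl activation (PhSO2Cl, pyridine, 0 °C), which leaves the C3–O bond intact and therefore retains configuration, returns 7.

Step 6. Most likely to go wrong: competing oxidation of the terminal alkyne, capture of the new hydroperoxide by the formaldehyde that is released, or methanolysis of the strained lactone during concentration. The fallback is ozone-free and makes the hydroperoxy ketal by ketal–hydrogen peroxide exchange. It sets out from 4 and comes back at 8.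
- Ketalisation (HC(OMe)3, catalytic TsOH) should give ethyl 4,4-dimethoxynon-8-ynoate F9.
- iBu2AlH at −78 °C should give 4,4-dimethoxynon-8-ynal F10.
- The cyclocondensation of step 5 should give (4R)-4-(3,3-dimethoxyoct-7-yn-1-yl)oxetan-2-one F11.
- Anhydrous H2O2 in Et2O with catalytic acid at 0 °C should exchange one methoxy group for a hydroperoxy group and give 8.

Step 10. Most likely to go wrong: cleavage of the O–O bond by zerovalent palladium, phosphine or monovalent copper, or oxidative homocoupling of the alkyne. The fallback completes the chain before any peroxide exists and dispenses with ozone. It sets out from 4 and 14 and comes back at 15.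
- Sonogashira coupling of 4 with 14 (Pd(PPh3)4, CuI, Et3N) should give ethyl (10E)-4-oxoicosa-10,19-dien-8-ynoate F12.
- Ketalisation should give ethyl (10E)-4,4-dimethoxyicosa-10,19-dien-8-ynoate F13.
- iBu2AlH at −78 °C should give (10E)-4,4-dimethoxyicosa-10,19-dien-8-ynal F14.
- The cyclocondensation of step 5 should give (4R)-4-[(9E)-3,3-dimethoxynonadeca-9,18-dien-7-yn-1-yl]oxetan-2-one F15.
- Exchange with anhydrous H2O2 under acid catalysis should give (4R)-4-[(9E)-3-hydroperoxy-3-methoxynonadeca-9,18-dien-7-yn-1-yl]oxetan-2-one F16.
- The conditions of step 7 should then give 15 directly.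

## Further compounds

F1 | step 7 | (3R)-6-methylideneundec-10-yne-1,3-diol | C#CCCCC(=C)CC[C@@H](O)CCO
F2 | step 7 | (3R)-3-hydroxy-6-methylideneundec-10-yn-1-yl 4-methylbenzenesulfonate | C#CCCCC(=C)CC[C@@H](O)CCOS(=O)(=O)c1ccc(C)cc1
F3 | step 7 | (2R)-2-(3-methylideneoct-7-yn-1-yl)oxetane | C#CCCCC(=C)CC[C@@H]1CCO1
F4 | step 7 | (2R)-2-(3-hydroperoxy-3-methoxyoct-7-yn-1-yl)oxetane, both epimers at the ketal carbon | C#CCCCC(OC)(OO)CC[C@@H]1CCO1
F5 | step 7 | 2-[(3S,6R)-6-methoxy-6-(pent-4-yn-1-yl)-1,2-dioxan-3-yl]ethan-1-ol | C#CCCC[C@]1(OC)CC[C@@H](CCO)OO1
F6 | step 5 | ethyl 6-methylidene-3-oxoundec-10-ynoate | CCOC(=O)CC(=O)CCC(=C)CCCC#C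
F7 | step 5 | ethyl (3R)-3-hydroxy-6-methylideneundec-10-ynoate | CCOC(=O)C[C@H](O)CCC(=C)CCCC#C
F8 | step 5 | (3R)-3-hydroxy-6-methylideneundec-10-ynoic acid | OC(=O)C[C@H](O)CCC(=C)CCCC#C
F9 | step 6 | ethyl 4,4-dimethoxynon-8-ynoate | CCOC(=O)CCC(OC)(OC)CCCC#C
F10 | step 6 | 4,4-dimethoxynon-8-ynal | O=CCCC(OC)(OC)CCCC#C
F11 | step 6 | (4R)-4-(3,3-dimethoxyoct-7-yn-1-yl)oxetan-2-one | C#CCCCC(OC)(OC)CC[C@@H]1CC(=O)O1
F12 | step 10 | ethyl (10E)-4-oxoicosa-10,19-dien-8-ynoate | CCOC(=O)CCC(=O)CCCC#C/C=C/CCCCCCCC=C
F13 | step 10 | ethyl (10E)-4,4-dimethoxyicosa-10,19-dien-8-ynoate | CCOC(=O)CCC(OC)(OC)CCCC#C/C=C/CCCCCCCC=C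
F14 | step 10 | (10E)-4,4-dimethoxyicosa-10,19-dien-8-ynal | O=CCCC(OC)(OC)CCCC#C/C=C/CCCCCCCC=C
F15 | step 10 | (4R)-4-[(9E)-3,3-dimethoxynonadeca-9,18-dien-7-yn-1-yl]oxetan-2-one | C=CCCCCCCC/C=C/C#CCCCC(OC)(OC)CC[C@@H]1CC(=O)O1
F16 | step 10 | (4R)-4-[(9E)-3-hydroperoxy-3-methoxynonadeca-9,18-dien-7-yn-1-yl]oxetan-2-one, both epimers at the ketal carbon | C=CCCCCCCC/C=C/C#CCCCC(OC)(OO)CC[C@@H]1CC(=O)O1
A1 | alternative 1 | methyl (2E)-6-hydroperoxy-6-methoxyundec-2-en-10-ynoate | COC(=O)/C=C/CCC(OC)(OO)CCCC#C
A2 | alternative 1 | methyl 2-[6-methoxy-6-(pent-4-yn-1-yl)-1,2-dioxan-3-yl]acetate, racemic | COC(=O)CC1CCC(OC)(CCCC#C)OO1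
A3 | alternative 2 | methyl (3R)-6-hydroperoxy-6-methoxy-3-(methanesulfonyloxy)undec-10-ynoate | COC(=O)C[C@H](OS(C)(=O)=O)CCC(OC)(OO)CCCC#C
A4 | alternative 2 | methyl 2-[(3S,6R)-6-methoxy-6-(pent-4-yn-1-yl)-1,2-dioxan-3-yl]acetate | C#CCCC[C@]1(OC)CC[C@@H](CC(=O)OC)OO1
A5 | alternative 3 | methyl 2-[2-hydroxy-2-(pent-4-yn-1-yl)cyclobutyl]acetate, racemic | COC(=O)CC1CCC1(O)CCCC#C
A6 | alternative 3 | methyl 2-[6-hydroxy-6-(pent-4-yn-1-yl)-1,2-dioxan-3-yl]acetate, racemic | COC(=O)CC1CCC(O)(CCCC#C)OO1
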